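## Retrosynthetic overview

1. The C8 hydroperoxide and the 6E alkene come last, from a Schenck ene reaction of singlet oxygen on the 7,8-alkene of the 8-deshydroperoxy lactone.
2. The δ-lactone (second ring) forms when the C16 carboxylic acid opens a (3S,4S)-epoxide at C3 with inversion, giving 3R and the free 4S hydroxyl; C1–H comes from reductive detosylation and C15 from equilibration.
3. The 14-membered carbocycle (first ring) is closed at C1: the tosyl-stabilised β-carbanion (homoenolate) of 2-methylpropanoic acid is alkylated twice, at C14 and at the glycidylic C2, by a bis-epoxy bis-tosylate ([13+1] annulation).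
4. The bis-tosylate comes from (2E,6E)-farnesyl acetate: SeO2 oxidation at C13, two Sharpless epoxidations (11S,12S and 3S,4S), and C14 added by oxidation, Wittig methylenation and hydroboration.

Assumption: positions are given in cembrane numbering (ring C1–C14, lactone C16–O–C3, methyls C17–C20), and (2E,6E)-farnesyl acetate, methacrylic acid and sodium 4-methylbenzenesulfinate are bought.

## Route

Step 1
Reactants: 1 (2E,6E)-farnesyl acetate
Product: 2 (2E,6E,10E)-12-hydroxy-3,7,11-trimethyldodeca-2,6,10-trien-1-yl acetate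
Conditions: SeO2 (cat.), t-BuOOH, salicylic acid (cat.), CH2Cl2, 0 °C → rt
Reagents that add atoms: tert-butyl hydroperoxide (CC(C)(C)OO)
Why: Riley-type allylic oxidation (ene reaction then [2,3]-shift) selects the (E)-methyl of the terminal, most electron-rich trisubstituted alkene and gives the (E)-allylic alcohol at the future C13 without creating a stereocentre.

Step 2
Reactants: 2 (2E,6E,10E)-12-hydroxy-3,7,11-trimethyldodeca-2,6,10-trien-1-yl acetate
Product: 3 (2E,6E)-9-[(2S,3S)-3-(hydroxymethyl)-3-methyloxiran-2-yl]-3,7-dimethylnona-2,6-dien-1-yl acetate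
Conditions: Ti(OiPr)4 (10 mol%), L-(+)-diethyl tartrate (12 mol%), t-BuOOH, 4 Å MS, CH2Cl2, −20 °C
Reagents that add atoms: tert-butyl hydroperoxide (CC(C)(C)OO)
Why: Sharpless asymmetric epoxidation acts only on the free allylic alcohol, and the L-(+)-tartrate delivers oxygen to the face that gives the (11S,12S)-epoxide.

Step 3
Reactants: 3 (2E,6E)-9-[(2S,3S)-3-(hydroxymethyl)-3-methyloxiran-2-yl]-3,7-dimethylnona-2,6-dien-1-yl acetate
Product: 4 (2E,6E)-9-[(2S,3R)-3-formyl-3-methyloxiran-2-yl]-3,7-dimethylnona-2,6-dien-1-yl acetate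
Conditions: TEMPO (10 mol%), PhI(OAc)2, CH2Cl2, rt
Reagents that add atoms: none
Why: Oxoammonium (TEMPO) oxidation takes the primary alcohol to the aldehyde under neutral conditions, and the α-quaternary epoxy aldehyde cannot epimerise (the descriptor at C12 changes by priority only).

Step 4
Reactants: 4 (2E,6E)-9-[(2S,3R)-3-formyl-3-methyloxiran-2-yl]-3,7-dimethylnona-2,6-dien-1-yl acetate
Product: 5 (2E,6E)-9-[(2S,3S)-3-ethenyl-3-methyloxiran-2-yl]-3,7-dimethylnona-2,6-dien-1-yl acetate
Conditions: Ph3PCH3Br, KN(SiMe3)2, THF, −78 → 0 °C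
Reagents that add atoms: methyltriphenylphosphonium bromide (C[P+](c1ccccc1)(c1ccccc1)c1ccccc1.[Br-])
Why: Wittig methylenation of the aldehyde installs C14 as a vinyl carbon much faster than the ylide attacks the acetate, and no stereocentre is touched.

Step 5
Reactants: 5 (2E,6E)-9-[(2S,3S)-3-ethenyl-3-methyloxiran-2-yl]-3,7-dimethylnona-2,6-dien-1-yl acetate
Product: 7 (2E,6E)-9-[(2S,3S)-3-(2-hydroxyethyl)-3-methyloxiran-2-yl]-3,7-dimethylnona-2,6-dien-1-ol, via B-alkyl-9-BBN adduct 6 (not isolated)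
Conditions: 9-BBN, THF, 0 °C → rt; then NaOH, H2O2, H2O, 0 °C → rt
Reagents that add atoms: 9-borabicyclo[3.3.1]nonane (B1C2CCCC1CCC2); hydrogen peroxide (OO)
Why: Anti-Markovnikov hydroboration–oxidation with 9-BBN is selective for the monosubstituted vinyl group over the trisubstituted alkenes and places boron on C14 in 6, which the alkaline peroxide replaces by the primary hydroxyl while also saponifying the acetate to free the allylic alcohol.

Step 6
Reactants: 7 (2E,6E)-9-[(2S,3S)-3-(2-hydroxyethyl)-3-methyloxiran-2-yl]-3,7-dimethylnona-2,6-dien-1-ol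
Product: 8 [(2S,3S)-3-{(3E)-6-[(2S,3S)-3-(2-hydroxyethyl)-3-methyloxiran-2-yl]-4-methylhex-3-en-1-yl}-3-methyloxiran-2-yl]methanol
Conditions: Ti(OiPr)4 (20 mol%), L-(+)-diethyl tartrate (25 mol%), t-BuOOH, 4 Å MS, CH2Cl2, −20 °C
Reagents that add atoms: tert-butyl hydroperoxide (CC(C)(C)OO)
Why: A second Sharpless asymmetric epoxidation with the same tartrate sets the (3S,4S)-epoxide on the allylic alcohol, while the isolated 7,8-alkene and the remote primary alcohol are not substrates.

Step 7
Reactants: 8 [(2S,3S)-3-{(3E)-6-[(2S,3S)-3-(2-hydroxyethyl)-3-methyloxiran-2-yl]-4-methylhex-3-en-1-yl}-3-methyloxiran-2-yl]methanol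
Product: 9 bis(4-methylbenzenesulfonate) of 8 (tosylates on the C2 and C14 oxygens)
Conditions: TsCl (2.5 equiv), Et3N, DMAP (cat.), CH2Cl2, 0 °C
Reagents that add atoms: 4-methylbenzenesulfonyl chloride (Cc1ccc(cc1)S(=O)(=O)Cl)
Why: Sulfonylation of both primary alcohols gives the α,ω-bis-electrophile with all four stereocentres untouched, and both ends are destined for the same carbon, so no differentiation is needed.

Step 8
Reactants: 10 methacrylic acid
Product: 11 2-methyl-3-[(4-methylphenyl)sulfonyl]propanoic acid (racemic)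
Conditions: sodium 4-methylbenzenesulfinate, AcOH, H2O, 100 °C
Reagents that add atoms: sodium 4-methylbenzenesulfinate ([Na+].[O-]S(=O)c1ccc(C)cc1)
Why: Sulfa-Michael addition of the sulfinate to the acrylic acid gives the β-sulfonyl acid, whose C15 centre is racemic and is equilibrated later.

Step 9
Reactants: 9 bis(4-methylbenzenesulfonate) of 8; 11 2-methyl-3-[(4-methylphenyl)sulfonyl]propanoic acid
Product: 15 (3R,4S,7E,11S,12S)-11,12-epoxy-4-hydroxy-1-[(4-methylphenyl)sulfonyl]cembr-7-en-16,3-olide (mixture at C1 and C15), via dilithio homoenolate 12 (not isolated), via C14-alkylated lithium carboxylate 13 (not isolated), via macrocyclic epoxy acid 14 (not isolated)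
Conditions: 11, n-BuLi (2.05 equiv), THF–DMPU, −78 °C; 9, −78 → −20 °C; dilute to 2 mM, LiN(iPr)2 (1.2 equiv, syringe pump), −40 → 0 °C; AcOH; PPTS (5 mol%), CH2Cl2, 0 °C
Reagents that add atoms: none
Why: Proposed new method: the α-sulfonyl carbanion of dilithiated 11 is a β-carbanion of a propanoate (a homoenolate, so C1 is nucleophilic) that first displaces the unhindered C14 tosylate and, after a second deprotonation at high dilution, the glycidylic C2 tosylate to close the 14-membered ring (closest known chemistry: alkylation of dilithiated 3-sulfonylpropanoic acids and sulfone-carbanion macrocyclisations), after which the C16 acid opens the 3,4-epoxide 6-exo with inversion at C3 to give the (3R,4S) hydroxy lactone, C1 and C15 being left undefined.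

Step 10
Reactants: 15 (3R,4S,7E,11S,12S)-11,12-epoxy-4-hydroxy-1-[(4-methylphenyl)sulfonyl]cembr-7-en-16,3-olide
Product: 17 (1R,3R,4S,7E,11S,12S,15S)-11,12-epoxy-4-hydroxycembr-7-en-16,3-olide, via C15-epimeric lactone mixture 16 (not isolated)
Conditions: SmI2, HMPA, MeOH, THF, −78 °C; then DBU, PhMe, 60 °C
Reagents that add atoms: none
Why: Single-electron reductive desulfonylation gives a C1 carbanion that is protonated from the outer face of the bridged bicycle (C14 equatorial, cis to C4, 1R), and DBU then equilibrates the enolisable C15 to the all-equatorial 15S epimer.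

Step 11
Reactants: 17 (1R,3R,4S,7E,11S,12S,15S)-11,12-epoxy-4-hydroxycembr-7-en-16,3-olide
Product: 18 (1R,3R,4S,6E,8S,11S,12S,15S)-11,12-epoxy-8-hydroperoxy-4-hydroxycembr-6-en-16,3-olide (CNP0297487.4)
Conditions: O2, hν (visible), tetraphenylporphyrin (cat.), CH2Cl2, −20 °C; no reductive work-up; HPLC
Reagents that add atoms: oxygen (O=O)
Why: In the Schenck ene reaction singlet oxygen bonds to the more substituted C8 and abstracts a C6 hydrogen from the disubstituted side of the only alkene, moving it to C6=C7 (E); the C8 configuration is substrate-controlled and the 8S isomer is separated from its 8-epimer and the 7-hydroperoxy-8(19)-ene isomers.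

## Compound list

1 | (2E,6E)-farnesyl acetate | CC(C)=CCC/C(C)=C/CC/C(C)=C/COC(C)=O | starting material
2 | (2E,6E,10E)-12-hydroxy-3,7,11-trimethyldodeca-2,6,10-trien-1-yl acetate | OC/C(C)=C/CC/C(C)=C/CC/C(C)=C/COC(C)=O | intermediate
3 | (2E,6E)-9-[(2S,3S)-3-(hydroxymethyl)-3-methyloxiran-2-yl]-3,7-dimethylnona-2,6-dien-1-yl acetate | OC[C@]1(C)O[C@H]1CC/C(C)=C/CC/C(C)=C/COC(C)=O | intermediate
4 | (2E,6E)-9-[(2S,3R)-3-formyl-3-methyloxiran-2-yl]-3,7-dimethylnona-2,6-dien-1-yl acetate | O=C[C@]1(C)O[C@H]1CC/C(C)=C/CC/C(C)=C/COC(C)=O | intermediate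
5 | (2E,6E)-9-[(2S,3S)-3-ethenyl-3-methyloxiran-2-yl]-3,7-dimethylnona-2,6-dien-1-yl acetate | C=C[C@]1(C)O[C@H]1CC/C(C)=C/CC/C(C)=C/COC(C)=O | intermediate
6 | B-alkyl-9-BBN adduct of 5 (boron on C14) | C1CCC2CCCC1B2CC[C@]1(C)O[C@H]1CC/C(C)=C/CC/C(C)=C/COC(C)=O | intermediate (not isolated)
7 | (2E,6E)-9-[(2S,3S)-3-(2-hydroxyethyl)-3-methyloxiran-2-yl]-3,7-dimethylnona-2,6-dien-1-ol | OCC[C@]1(C)O[C@H]1CC/C(C)=C/CC/C(C)=C/CO | intermediate
8 | [(2S,3S)-3-{(3E)-6-[(2S,3S)-3-(2-hydroxyethyl)-3-methyloxiran-2-yl]-4-methylhex-3-en-1-yl}-3-methyloxiran-2-yl]methanol | OCC[C@]1(C)O[C@H]1CC/C(C)=C/CC[C@]1(C)O[C@H]1CO | intermediate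
9 | bis(4-methylbenzenesulfonate) of 8 | Cc1ccc(cc1)S(=O)(=O)OCC[C@]1(C)O[C@H]1CC/C(C)=C/CC[C@]1(C)O[C@H]1COS(=O)(=O)c1ccc(C)cc1 | intermediate
10 | methacrylic acid | CC(=C)C(=O)O | starting material
11 | 2-methyl-3-[(4-methylphenyl)sulfonyl]propanoic acid (racemic) | CC(CS(=O)(=O)c1ccc(C)cc1)C(=O)O | intermediate
12 | dilithio homoenolate of 11 (lithium 3-lithio-2-methyl-3-tosylpropanoate) | [Li+].[Li+].[O-]C(=O)C(C)[CH-]S(=O)(=O)c1ccc(C)cc1 | intermediate (not isolated)
13 | C14-alkylated lithium carboxylate (C1–C14 bond formed, C2 tosylate intact; mixture at C1 and C15) | [Li+].[O-]C(=O)C(C)C(S(=O)(=O)c1ccc(C)cc1)CC[C@]1(C)O[C@H]1CC/C(C)=C/CC[C@]1(C)O[C@H]1COS(=O)(=O)c1ccc(C)cc1 | intermediate (not isolated)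
14 | macrocyclic epoxy acid: 2-[(3S,4S,7E,11S,12S)-3,4:11,12-diepoxy-4,8,12-trimethyl-1-tosylcyclotetradec-7-en-1-yl]propanoic acid (mixture at C1 and C15) | OC(=O)C(C)C1(S(=O)(=O)c2ccc(C)cc2)CC[C@]2(C)O[C@H]2CC/C(C)=C/CC[C@]2(C)O[C@H]2C1 | intermediate (not isolated)
15 | (3R,4S,7E,11S,12S)-11,12-epoxy-4-hydroxy-1-[(4-methylphenyl)sulfonyl]cembr-7-en-16,3-olide (mixture at C1 and C15) | CC1C(=O)O[C@@H]2CC1(S(=O)(=O)c3ccc(C)cc3)CC[C@]3(C)O[C@H]3CC/C(C)=C/CC[C@]2(C)O | intermediate
16 | (1R,3R,4S,7E,11S,12S)-11,12-epoxy-4-hydroxycembr-7-en-16,3-olide as C15-epimer mixture | CC1C(=O)O[C@@H]2C[C@H]1CC[C@]1(C)O[C@H]1CC/C(C)=C/CC[C@]2(C)O | intermediate (not isolated)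
17 | (1R,3R,4S,7E,11S,12S,15S)-11,12-epoxy-4-hydroxycembr-7-en-16,3-olide | C[C@@H]1C(=O)O[C@@H]2C[C@H]1CC[C@]1(C)O[C@H]1CC/C(C)=C/CC[C@]2(C)O | intermediate
18 | (1R,3R,4S,6E,8S,11S,12S,15S)-11,12-epoxy-8-hydroperoxy-4-hydroxycembr-6-en-16,3-olide (CNP0297487.4) | C[C@@H]1C(=O)O[C@@H]2C[C@H]1CC[C@]1(C)O[C@H]1CC[C@](C)(OO)/C=C/C[C@]2(C)O | target

## Step count and risks

Total step count: 11. Longest linear sequence: 10 (steps 1–7 and 9–11, from 1); step 8 is a one-step side branch.

**Most likely to fail, 1: step 9.** The one-flask double alkylation needs the C14 tosylate to react before the glycidylic one. If C2 is alkylated first, the C1 carbanion will attack the adjacent epoxide and form a cyclopropane instead of closing the ring. Closing a 14-membered ring onto a quaternary sulfone carbon is also slow.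
Fallback (sets out from 8, returns at 15): tosylate only the C14 hydroxyl of 8 (TsCl 1.0 equiv, 2,4,6-collidine, CH2Cl2, −30 °C; the glycidol hydroxyl is the less nucleophilic one) to give the C14 mono-tosylate F1. Alkylate F1 with 12, carrying the glycidol as its lithium alkoxide, to give the glycidol acid F2. Then close the ring by a Payne rearrangement–opening instead of a sulfonate displacement (LiN(iPr)2 3.3 equiv, THF–DMPU, −20 °C → rt). The primary alkoxide isomerises to the terminal 2,3-epoxide with inversion at C3, and the C1 carbanion opens it at C2. This gives the macrocyclic dihydroxy acid F3 with the C3 oxygen already in place, and F3 lactonises (PPTS, PhMe, 40 °C) to 15. In this sequence no carbanion is ever formed next to the 3,4-epoxide.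

**Most likely to fail, 2: step 11.** Singlet oxygen will give four hydroperoxides (8S, 8R and the two 7-hydroperoxy-8(19)-enes); a realistic isolated yield of 18 is 20–30 %, and the face selectivity at C8 cannot be predicted with confidence.
Fallback (sets out from 17, returns at 18): treat 17 with N-(phenylseleno)phthalimide and anhydrous H2O2 in Et2O with PPTS (cat.) at −40 °C. This proposed anti hydroperoxyselenenylation (the analogue of hydroxyselenenylation) puts the hydroperoxide on the tertiary C8 and the selenide on C7, giving the (7R,8S) β-hydroperoxy selenide F5. Oxidation (H2O2, pyridine, 0 °C) and selenoxide syn-elimination can only run towards C6, because C8 carries no hydrogen, and so give the 6E alkene of 18 with no 8(19)-ene regioisomer. The C8 face selectivity remains substrate-controlled.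

**Most likely to fail, 3: step 10.** The C1 configuration rests on outer-face protonation of a short-lived carbanion and may come out as a mixture.
Fallback (sets out from 15, returns at 17): eliminate the sulfinate with DBU (CH2Cl2, rt) to the tetrasubstituted α,β-unsaturated lactone F4. Conjugate reduction (Mg, MeOH, 0 °C, or [CuH(PPh3)]6 in PhMe) then adds hydrogen to C1 of the enoate anti to the C3 substituent, the usual sense for 6-substituted 5,6-dihydropyran-2-ones. A final DBU equilibration of C15 gives 17.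

Further compounds
F1 | step 9 | C14 mono-tosylate of 8: 2-[(2S,3S)-3-{(3E)-6-[(2S,3S)-3-(hydroxymethyl)-2-methyloxiran-2-yl]-3-methylhex-3-en-1-yl}-2-methyloxiran-2-yl]ethyl 4-methylbenzenesulfonate | Cc1ccc(cc1)S(=O)(=O)OCC[C@]1(C)O[C@H]1CC/C(C)=C/CC[C@]1(C)O[C@H]1CO
F2 | step 9 | glycidol acid: C14-alkylated 2-methyl-3-tosylpropanoic acid with free C2 hydroxyl (mixture at C1 and C15) | OC(=O)C(C)C(S(=O)(=O)c1ccc(C)cc1)CC[C@]1(C)O[C@H]1CC/C(C)=C/CC[C@]1(C)O[C@H]1CO
F3 | step 9 | macrocyclic dihydroxy acid: 2-[(3R,4S,7E,11S,12S)-11,12-epoxy-3,4-dihydroxy-4,8,12-trimethyl-1-tosylcyclotetradec-7-en-1-yl]propanoic acid (mixture at C1 and C15) | OC(=O)C(C)C1(S(=O)(=O)c2ccc(C)cc2)CC[C@]2(C)O[C@H]2CC/C(C)=C/CC[C@](C)(O)[C@H](O)C1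
F4 | step 10 | (3R,4S,7E,11S,12S)-11,12-epoxy-4-hydroxycembra-1(15),7-dien-16,3-olide | CC1=C2CC[C@]3(C)O[C@H]3CC/C(C)=C/CC[C@](C)(O)[C@@H](C2)OC1=O
F5 | step 11 | (1R,3R,4S,7R,8S,11S,12S,15S)-11,12-epoxy-8-hydroperoxy-4-hydroxy-7-(phenylselanyl)cembran-16,3-olide | C[C@@H]1C(=O)O[C@@H]2C[C@H]1CC[C@]1(C)O[C@H]1CC[C@](C)(OO)[C@H]([Se]c1ccccc1)CC[C@]2(C)O
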